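## Structural features

The target 23 has two ring systems joined by one C–C bond: a 7-methoxycoumarin (benzene ring fused to an α-pyranone) whose C3 carries C1' of a cyclohex-2-ene-1,4-dione. In the carbocycle, C1'=C2' is the alkene, C3' and C6' are the ketones, C5' is a methylene, and C4' is a fully substituted carbinol bearing the hydroxyl group and the prenyl chain. C4' (R) is the only stereocentre, so nothing relative has to be controlled; the task is absolute control at a quaternary oxygenated carbon that lies α to one ketone and β to the other. The fragile part is the β-hydroxy ketone array C4'(OH)–C5'H2–C6'(=O): loss of water would turn the ring into a 2,5-disubstituted benzoquinone, and base or strong acid invites it. The α-ketol at C3'/C4', the electrophilic coumarin (C2 and C4) and the acid- and borane-sensitive prenyl alkene set further limits. The real difficulty is to bring an enantiopure tertiary carbinol into a ring that reaches the enedione oxidation level only at the very end and under neutral conditions. The key step uses the fact that C1' is both the alkene carbon of the carbocycle and the atom bonded to coumarin C3, that is, the ketone carbon of a 3-acylcoumarin, while C2' can be the methyl group of a C3' methyl ketone; the C1'=C2' bond and the six-membered ring then form together by intramolecular aldol condensation.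

## Logic of the disconnections

23 ⇒ 22 ⇒ 21. No skeletal bond is cut. The C6' carbonyl of 23 is traced to the secondary allylic alcohol of 22, and the two hydroxyl groups of 22 to the silyl ethers of 21. The reason is the β-hydroxy ketone of 23: while C6' is a carbinol the ring cannot lose water towards the quinone, so the carbonyl is best made last. The gain is that all earlier intermediates are robust. The demand is a final oxidation that is neutral, touches only the allylic secondary alcohol and tolerates the free tertiary one, preceded by the desilylation.

21 ⇒ 19 (through 20). The C1'=C2' double bond is cut, which opens the carbocycle into a methyl ketone (C2', C3') and a 3-acyl ketone (C1'). C1' is electrophilic and not enolisable on the coumarin side, C3' can enolise only towards C2', and the bond closes a six-membered ring. The gain is an acyclic precursor whose only stereocentre of consequence is C4'. The demand is closure at C1' alone under conditions mild enough for the coumarin and the silyl ethers; keeping C6' as a silyl ether answers the first point.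

19 ⇒ 17 + 18. The coumarin C3=C4 double bond and the lactone O1–C2 bond are cut, the classical division of a 3-acylcoumarin into a β-keto ester and a salicylaldehyde. This removes the whole heteroaromatic unit in one step and leaves a purchasable aldehyde. The demand is that the active methylene of 17 condenses with the aldehyde faster than with the internal methyl ketone.

17 ⇒ 15 ⇒ 14 ⇒ 11 + 12. The C1' carbonyl of 17 is traced to the alkyne of 15 (formal hydration), the C6' silyl ether to the alcohol of 14, and the C6'–C1' bond is then cut between an aldehyde and an acetylide. The three carbons C1', coumarin C3 and coumarin C2 thus arrive from 12 in one bond formation, and C6' arrives at the alcohol level that the key step requires. The demands are three: the acetylide must choose the aldehyde over the hindered ketone of 11, the C6' hydroxyl must be silylated before the hydration, and the hydration must place oxygen on the alkyne carbon remote from the ester. No control is needed at C6'.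

11 ⇒ 10 ⇒ 9. The aldehyde of 11 is traced to the primary alcohol of 10, and the C2'–C3' bond is cut so that the methyl ketone becomes a lactone carbonyl plus a methyl nucleophile. A five-membered lactone holds C3' at the acid level and C6' at the alcohol level at once, and ring opening frees both ends in one step. The demand is a single addition of the methyl nucleophile and a mild oxidation of a γ-hydroxy ketone.

9 ⇒ 8 ⇒ 5. The O–Si bond is cut, then the lactone C–O bond, with C6' returned to the acid level and C3' to the acylal carbonyl of 5. This links the lactone to a malic acid skeleton whose two carboxyl groups are already differentiated (one free, one in the acetal ring). The demand is a reduction of the free acid that spares both the acetal lactone and the prenyl double bond, which rules out borane.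

5 ⇒ 2 + 3 (through 4), and 2 ⇒ 1. The C4'–CH2 bond of the prenyl group is cut at an enolate, and the acetal is then removed. The stereocentre of 1 is lost in enolate 4, but its information is stored in the tert-butyl-bearing acetal carbon of 2 and is returned when 3 enters trans to that group. The quaternary carbinol thus comes from a chiral-pool acid with net retention: 4'R in 23 corresponds to (R)-configured 1. The demand is clean formation of the cis acetal and of the dianion at low temperature.

## Other disconnections considered

Alternative 1: The cut is made at C4' itself. The C4'–O bond and the C4'–CH2 bond of the prenyl chain are traced to the oxirane of epoxy alcohol A2, whose ring methylene is the first prenyl carbon, whose hydroxymethyl group becomes C3' and whose silyloxyethyl arm becomes C5'–C6'.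
- Forward key step: a Sharpless asymmetric epoxidation (Ti(OiPr)4, D-(−)-tartrate ester, alkyl hydroperoxide) of the 1,1-disubstituted allylic alcohol A1, which by the usual facial rule should give the (R)-oxirane A2. Opening at the ring methylene with an isobutenyl organometallic nucleophile would then complete the prenyl group and free the tertiary hydroxyl.
- In its favour: catalyst control by a well-understood reaction, both enantiomers equally accessible, an achiral precursor, and no cryogenic dianion chemistry.
- Against it here: 2-substituted allylic alcohols are the less selective substrate class for this epoxidation, and their small 2,2-disubstituted epoxy alcohols are prone to ring opening under the titanium conditions, so the enantiomeric purity of C4' would rest on one imperfect step. A1 needs a selective monosilylation between two primary hydroxyl groups. After the opening, the hydroxymethyl group must still be taken to the methyl ketone (oxidation, methyl addition, oxidation) and the silyl ether to the aldehyde, so the sequence rejoins the chosen route only at 11, in more steps than the four that lead from 5 to 11.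
- Comparison: structurally both plans install C4' before the ring exists and both leave ring formation to the same aldol closure, so this alternative changes the source of chirality, not the strategy. Mechanistically it trades substrate control from the chiral pool for catalyst control. In step economy it is the longer. It is the equal of the chosen plan in the reliability of each reaction type, and the better one in not depending on the less common enantiomer of malic acid and in giving either antipode at will.

Alternative 2: Two ring bonds are cut at once, C1'–C6' and C2'–C3'. This divides the target into the sulfonyl butanolide A3 (C3' to C6' with the stereocentre; C3' is the lactone carbonyl and C6' bears the sulfonyl group and the ring oxygen) and the nitrovinylcoumarin A4 (C1', C2' and the coumarin).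
- Forward key step: A3, deprotonated at C6' with a lithium amide base, would add to the nitroalkene carbon C1' of A4. The nitronate carbon C2' would then attack the lactone carbonyl C3' in a Dieckmann-like 6-exo-trig closure, collapse at C6' would expel sulfinate to reveal the C6' ketone, and loss of nitrite would install the C1'=C2' alkene. The product is A5, the triethylsilyl ether of 23.
- In its favour: it is convergent, forms two C–C bonds and the ring in one flask, arrives directly at the enedione level, and leaves a single desilylation. A3 could be derived from 9 in a few steps (oxidation at C6' to the acid-aldehyde level, exchange for a thiol, oxidation at sulfur), so the stereocentre has the same source.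
- Against it here: this annulation is best supported for aromatic sulfonyl lactones, where aromatisation pulls the sequence through. Here a nitronate would have to be acylated at carbon by a lactone carbonyl next to a quaternary silyloxy carbon. A4 offers a hard lithium carbanion three electrophilic sites (nitroalkene, coumarin C4, lactone) and is prone to anionic polymerisation. The oxidation at sulfur on the way to A3 must spare the prenyl alkene. A5 would form in a strongly basic medium although it is a β-silyloxy ketone with an acidic C5' methylene, the very arrangement that eliminates to the quinone, and the last step would release the β-hydroxy ketone under fluoride or acid instead of by a neutral oxidation.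
- Comparison: in step economy and in convergence this alternative is clearly the better one. In the origin and integrity of C4' the two plans are equal. Mechanistically the chosen plan asks for one bond formation under buffered amine catalysis with the sensitive oxidation level masked, whereas the alternative asks three consecutive anionic events to succeed with it unmasked; for that reason the longer route is preferred.

Alternative 3: The cut runs through C3'–C4' and C5'–C6', a retro-Diels–Alder division into the 1-acetoxy-3-(coumarinyl)butadiene A6 and α-(benzoyloxy)acrolein A7.
- Forward key step: A7 would be activated as its iminium ion by a chiral primary ammonium salt and would add to A6 to give cyclohexene A8, in which C4' is formed as a quaternary acyloxy aldehyde centre. The acetoxy group (ortho-directing) and the coumarinyl group (para-directing) both favour the required regiochemistry.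
- In its favour: the carbocycle and the stereocentre are made in one catalytic, enantioselective step from achiral components, and the C3' configuration is of no consequence because that carbon becomes a ketone.
- Against it here: A6 is a poor diene, since the coumarinyl group withdraws electrons and a single acetoxy group donates weakly, and it is itself a Michael acceptor towards the amine catalyst. A8 is at the wrong oxidation level at three ring positions and carries the wrong side chain. The aldehyde must be homologated by one carbon and olefinated next to a quaternary centre to give the prenyl group, the C3' acetate must be exchanged for a ketone, the C6' methylene must be oxidised in the presence of the allylic positions of the prenyl group, and the benzoate must be removed without elimination.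
- Comparison: in how the ring and the stereocentre are created this alternative is the better one (one catalytic step against a chiral-pool sequence), and it is the equal of the chosen plan in the regiochemical security of the ring-forming event. After the ring closure it is much the worse: the chosen plan closes the ring with every carbon and oxygen already in place and needs two steps to finish, whereas here a long and partly unselective series of adjustments would follow.

Key step: step 11

Remark on the chemistry: the addition in step 7 is not face-selective, so 14 to 22 are carried as mixtures of both C6' epimers and this centre is left undefined in their SMILES (the mixture converges in step 13); the configuration was checked from 1 to 23 and no structure needed correction (prenyl replaces hydrogen with retention in step 2, giving 4'R from (R)-malic acid), and the only changes to the plan are in reagents: no borane once the prenyl group is present, and silylation of C6' before the hydration.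

Step 1
Reactants: 1 (R)-malic acid
Product: 2 [(2R,4R)-2-tert-butyl-5-oxo-1,3-dioxolan-4-yl]acetic acid (cis acetal)
Conditions: t-BuCHO, p-TsOH (cat.), H2SO4 (cat.), pentane, reflux, Dean–Stark; recrystallisation
Reagents that add atoms: pivalaldehyde, CC(C)(C)C=O
Why: Acid-catalysed acetalisation of the α-hydroxy acid unit under water removal gives the five-membered dioxolanone in preference to the six-membered alternative. Under equilibrating conditions the cis isomer should dominate, so the new acetal centre (2R) is set by the existing carbinol centre, and crystallisation should remove the trans isomer.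

Step 2
Reactants: 2 [(2R,4R)-2-tert-butyl-5-oxo-1,3-dioxolan-4-yl]acetic acid; 3 prenyl bromide (1-bromo-3-methylbut-2-ene)
Product: 5 [(2R,4R)-2-tert-butyl-4-(3-methylbut-2-en-1-yl)-5-oxo-1,3-dioxolan-4-yl]acetic acid, via dilithium enolate carboxylate 4 (not isolated)
Conditions: LiN(SiMe3)2 (2.1 equiv), THF, −78 °C; then 3, −78 → −20 °C; 1 M HCl work-up
Reagents that add atoms: lithium bis(trimethylsilyl)amide, [Li+].C[Si](C)(C)[N-][Si](C)(C)C (lithium only, in 4)
Why: Enolate alkylation with self-regeneration of the stereocentre: in the planar enolate 4 the tert-butyl group on the acetal carbon shields one face, so 3 should enter trans to it in an SN2 reaction at its primary carbon, which puts prenyl where hydrogen stood (net retention, 4R). The free carboxylate keeps the side-chain methylene from being deprotonated, which avoids β-elimination of the ring oxygen.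

Step 3
Reactants: 5 [(2R,4R)-2-tert-butyl-4-(3-methylbut-2-en-1-yl)-5-oxo-1,3-dioxolan-4-yl]acetic acid
Product: 8 (3R)-3-hydroxy-3-(3-methylbut-2-en-1-yl)dihydrofuran-2(3H)-one, via mixed isobutyl carbonic anhydride 6 (not isolated), via hydroxyethyl dioxolanone 7 (not isolated)
Conditions: i-BuOCOCl, N-methylmorpholine, THF, −15 °C; NaBH4, H2O, 0 °C; crude 7, p-TsOH (cat.), CH2Cl2, 23 °C
Reagents that add atoms: isobutyl chloroformate, CC(C)COC(=O)Cl (atoms only in 6)
Why: Borohydride reduction of a mixed carbonic anhydride is selective for the activated acyl group and, unlike borane, leaves the trisubstituted prenyl alkene alone. The primary alcohol of 7 then attacks the acylal carbonyl (5-exo-trig translactonisation) and the acetal collapses with loss of pivalaldehyde; the carbinol centre is not touched, so its configuration is kept.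

Step 4
Reactants: 8 (3R)-3-hydroxy-3-(3-methylbut-2-en-1-yl)dihydrofuran-2(3H)-one
Product: 9 (3R)-3-(3-methylbut-2-en-1-yl)-3-(triethylsilyloxy)dihydrofuran-2(3H)-one
Conditions: Et3SiOTf, 2,6-lutidine, CH2Cl2, 0 °C
Reagents that add atoms: triethylsilyl triflate, CC[Si](CC)(CC)OS(=O)(=O)C(F)(F)F
Why: Standard silylation of a tertiary alcohol with a silyl triflate and a hindered base. The ether blocks alkoxide chemistry at C4' (retro-aldol, ketol shift) in the steps that follow.

Step 5
Reactants: 9 (3R)-3-(3-methylbut-2-en-1-yl)-3-(triethylsilyloxy)dihydrofuran-2(3H)-one
Product: 10 (3R)-3-(2-hydroxyethyl)-6-methyl-3-(triethylsilyloxy)hept-5-en-2-one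
Conditions: MeLi (1.1 equiv), Et2O, −78 °C; AcOH, −78 °C
Reagents that add atoms: methyllithium, [Li]C
Why: Mono-addition of methyllithium to a lactone: the lithium hemiketalate is stable at −78 °C and is shielded by the neighbouring quaternary silyloxy carbon, so the ketone is set free only on the cold quench and a second addition should not occur. The product may exist partly as its ring tautomer (cyclic hemiketal), which is of no consequence for the next step.

Step 6
Reactants: 10 (3R)-3-(2-hydroxyethyl)-6-methyl-3-(triethylsilyloxy)hept-5-en-2-one
Product: 11 (3R)-3-acetyl-6-methyl-3-(triethylsilyloxy)hept-5-enal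
Conditions: Dess–Martin periodinane, pyridine, CH2Cl2, 0 → 23 °C
Reagents that add atoms: none
Why: Dess–Martin oxidation of the primary alcohol under buffered, non-basic conditions, which spares the silyl ether and the alkene and does not enolise the 1,4-keto aldehyde. The aldehyde should be used at once, because such compounds cyclise by aldol reaction on standing.

Step 7
Reactants: 11 (3R)-3-acetyl-6-methyl-3-(triethylsilyloxy)hept-5-enal; 12 ethyl propiolate
Product: 14 ethyl (6R)-6-acetyl-4-hydroxy-9-methyl-6-(triethylsilyloxy)dec-8-en-2-ynoate (both C4 epimers), via lithium ethyl propiolate 13 (not isolated)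
Conditions: 12, LiN(SiMe3)2, THF, −78 °C; then 11, −78 °C; AcOH, −78 °C
Reagents that add atoms: lithium bis(trimethylsilyl)amide, [Li+].C[Si](C)(C)[N-][Si](C)(C)C (lithium only, in 13)
Why: 1,2-Addition of a lithium acetylide to an aldehyde; at −78 °C the aldehyde should react far faster than the methyl ketone next to the quaternary centre, and the weakly basic acetylide should enolise neither carbonyl. The new C6' carbinol forms without facial control, which is accepted because this centre becomes a ketone in step 13; the cold acidic quench prevents silyl migration to the new alkoxide.

Step 8
Reactants: 14 ethyl (6R)-6-acetyl-4-hydroxy-9-methyl-6-(triethylsilyloxy)dec-8-en-2-ynoate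
Product: 15 ethyl (6R)-6-acetyl-4-(tert-butyldimethylsilyloxy)-9-methyl-6-(triethylsilyloxy)dec-8-en-2-ynoate (both C4 epimers)
Conditions: t-BuMe2SiOTf, 2,6-lutidine, CH2Cl2, −78 °C
Reagents that add atoms: tert-butyldimethylsilyl triflate, CC(C)(C)[Si](C)(C)OS(=O)(=O)C(F)(F)F
Why: Standard silylation of a secondary propargylic alcohol with a silyl triflate and a non-nucleophilic base that cannot add to the ynoate. It is done before the hydration because a free γ-hydroxy β-keto ester would lactonise to a tetronic acid, and it gives C6' the mask that the key step needs.

Step 9
Reactants: 15 ethyl (6R)-6-acetyl-4-(tert-butyldimethylsilyloxy)-9-methyl-6-(triethylsilyloxy)dec-8-en-2-ynoate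
Product: 17 ethyl (6R)-6-acetyl-4-(tert-butyldimethylsilyloxy)-9-methyl-3-oxo-6-(triethylsilyloxy)dec-8-enoate (both C4 epimers), via β-morpholino enoate 16 (not isolated)
Conditions: morpholine, Et2O, 0 → 23 °C; then aq. oxalic acid, THF, 23 °C
Reagents that add atoms: morpholine, C1COCCN1 (atoms only in 16); water, O
Why: Two-stage hydration of an ynoate: conjugate addition of the secondary amine places nitrogen on the alkyne carbon remote from the ester (the future C1'), and mild acid hydrolysis of the vinylogous carbamate 16 gives the β-keto ester. Morpholine is chosen because it adds fast to the ynoate, is slow to form an enamine with the hindered methyl ketone and gives an easily hydrolysed adduct.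

Step 10
Reactants: 17 ethyl (6R)-6-acetyl-4-(tert-butyldimethylsilyloxy)-9-methyl-3-oxo-6-(triethylsilyloxy)dec-8-enoate; 18 2-hydroxy-4-methoxybenzaldehyde
Product: 19 3-[(4R)-4-acetyl-2-(tert-butyldimethylsilyloxy)-7-methyl-4-(triethylsilyloxy)oct-6-enoyl]-7-methoxy-2H-chromen-2-one (both C6' epimers)
Conditions: 18 (1.1 equiv), piperidine (cat.), AcOH (cat.), EtOH, 23 °C
Reagents that add atoms: none
Why: Knoevenagel condensation of the active methylene with the aldehyde followed by lactonisation of the phenol onto the ethyl ester, the classical route to 3-acylcoumarins. The intermolecular reaction with the unhindered aldehyde should outrun any closure of the active methylene onto the hindered C3' ketone, and lactonisation removes the adduct from equilibrium.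

Step 11
Reactants: 19 3-[(4R)-4-acetyl-2-(tert-butyldimethylsilyloxy)-7-methyl-4-(triethylsilyloxy)oct-6-enoyl]-7-methoxy-2H-chromen-2-one
Product: 21 3-[(4R)-6-(tert-butyldimethylsilyloxy)-4-(3-methylbut-2-en-1-yl)-3-oxo-4-(triethylsilyloxy)cyclohex-1-en-1-yl]-7-methoxy-2H-chromen-2-one (both C6' epimers), via tertiary aldol adduct 20 (not isolated)
Conditions: pyrrolidine, AcOH (0.5 equiv each), THF, 23 → 45 °C
Reagents that add atoms: none
Why: Pyrrolidinium acetate should convert the C3' methyl ketone into its enamine, which can form only towards C2' because C4' is fully substituted; C2' then adds to the C1' ketone and hydrolysis gives the tertiary aldol 20. The closure is a 6-(enolexo)-exo-trig attack that forms the C1'–C2' bond and the six-membered carbocycle, and E1cB loss of water through the C3' enol or enamine gives the C1'=C2' alkene, conjugated with the C3' ketone and with the coumarin. The closest known reaction type is the amine salt-mediated intramolecular aldol condensation of a methyl ketone onto an aryl ketone to give a 3-arylcyclohexenone. No stereocentre is formed: the carbinol centre of 20 disappears on dehydration, C4' carries no hydrogen and cannot epimerise, and the C6' mixture is carried on unchanged. The step needs closure at C1' only, and the substrate secures this because C6' is a silyl ether, so C1' is the single carbonyl that C2' can reach through a six-membered transition state (coumarin C2 and C4 would require eight-membered rings). C1' is activated as the acyl group of a 3-acylcoumarin, a vinylogous β-keto lactone, which should offset the hindrance from the neighbouring silyloxy carbon. With C6' masked, the C5' methylene is not acidic, so the C4' silyloxy group has no E1cB exit, and the dehydration of 20 can run only towards C2'. The buffered amine keeps conjugate addition to coumarin C4 reversible and should not open the lactone at this temperature.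

Step 12
Reactants: 21 3-[(4R)-6-(tert-butyldimethylsilyloxy)-4-(3-methylbut-2-en-1-yl)-3-oxo-4-(triethylsilyloxy)cyclohex-1-en-1-yl]-7-methoxy-2H-chromen-2-one
Product: 22 3-[(4R)-4,6-dihydroxy-4-(3-methylbut-2-en-1-yl)-3-oxocyclohex-1-en-1-yl]-7-methoxy-2H-chromen-2-one (both C6' epimers)
Conditions: HF·pyridine, pyridine, THF, 0 → 23 °C
Reagents that add atoms: none
Why: Fluoride-driven cleavage of both silyl ethers under buffered, weakly acidic conditions. It is done while C6' is still a carbinol, so the compound holds no β-hydroxy ketone that could lose water.

Step 13
Reactants: 22 3-[(4R)-4,6-dihydroxy-4-(3-methylbut-2-en-1-yl)-3-oxocyclohex-1-en-1-yl]-7-methoxy-2H-chromen-2-one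
Product: 23 3-[(4R)-4-hydroxy-4-(3-methylbut-2-en-1-yl)-3,6-dioxocyclohex-1-en-1-yl]-7-methoxy-2H-chromen-2-one (CNP0250763.1)
Conditions: MnO2 (activated, excess), CH2Cl2, 23 °C; filtration
Reagents that add atoms: none
Why: Heterogeneous oxidation with manganese dioxide is selective for the allylic secondary C6' carbinol, leaves the tertiary alcohol and the prenyl group alone, and converges both C6' epimers on one product. Neutral conditions with filtration as the only work-up should spare the new β-hydroxy ketone from dehydration to the quinone; C4' (R) is untouched.

Compound list

1 | (R)-malic acid, (2R)-2-hydroxybutanedioic acid | O[C@H](CC(=O)O)C(=O)O | starting material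
2 | [(2R,4R)-2-tert-butyl-5-oxo-1,3-dioxolan-4-yl]acetic acid (cis acetal) | OC(=O)C[C@H]1O[C@@H](C(C)(C)C)OC1=O | intermediate
3 | prenyl bromide, 1-bromo-3-methylbut-2-ene | CC(C)=CCBr | starting material
4 | dilithium enolate carboxylate of 2, dilithium (2R)-2-tert-butyl-5-(carboxylatomethyl)-1,3-dioxol-4-olate | [Li+].[Li+].[O-]C(=O)CC1=C([O-])O[C@H](C(C)(C)C)O1 | intermediate (not isolated)
5 | [(2R,4R)-2-tert-butyl-4-(3-methylbut-2-en-1-yl)-5-oxo-1,3-dioxolan-4-yl]acetic acid | OC(=O)C[C@@]1(CC=C(C)C)O[C@@H](C(C)(C)C)OC1=O | intermediate
6 | mixed anhydride of 5 with isobutyl hydrogen carbonate | CC(C)COC(=O)OC(=O)C[C@@]1(CC=C(C)C)O[C@@H](C(C)(C)C)OC1=O | intermediate (not isolated)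
7 | (2R,5R)-2-tert-butyl-5-(2-hydroxyethyl)-5-(3-methylbut-2-en-1-yl)-1,3-dioxolan-4-one | OCC[C@@]1(CC=C(C)C)O[C@@H](C(C)(C)C)OC1=O | intermediate (not isolated)
8 | (3R)-3-hydroxy-3-(3-methylbut-2-en-1-yl)dihydrofuran-2(3H)-one | O=C1OCC[C@]1(O)CC=C(C)C | intermediate
9 | (3R)-3-(3-methylbut-2-en-1-yl)-3-(triethylsilyloxy)dihydrofuran-2(3H)-one | O=C1OCC[C@]1(O[Si](CC)(CC)CC)CC=C(C)C | intermediate
10 | (3R)-3-(2-hydroxyethyl)-6-methyl-3-(triethylsilyloxy)hept-5-en-2-one | CC(=O)[C@@](O[Si](CC)(CC)CC)(CC=C(C)C)CCO | intermediate
11 | (3R)-3-acetyl-6-methyl-3-(triethylsilyloxy)hept-5-enal | CC(=O)[C@@](O[Si](CC)(CC)CC)(CC=C(C)C)CC=O | intermediate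
12 | ethyl propiolate | C#CC(=O)OCC | starting material
13 | lithium ethyl propiolate, ethyl 3-lithioprop-2-ynoate | [Li+].[C-]#CC(=O)OCC | intermediate (not isolated)
14 | ethyl (6R)-6-acetyl-4-hydroxy-9-methyl-6-(triethylsilyloxy)dec-8-en-2-ynoate, both C4 epimers | CCOC(=O)C#CC(O)C[C@](O[Si](CC)(CC)CC)(CC=C(C)C)C(C)=O | intermediate
15 | ethyl (6R)-6-acetyl-4-(tert-butyldimethylsilyloxy)-9-methyl-6-(triethylsilyloxy)dec-8-en-2-ynoate, both C4 epimers | CCOC(=O)C#CC(O[Si](C)(C)C(C)(C)C)C[C@](O[Si](CC)(CC)CC)(CC=C(C)C)C(C)=O | intermediate
16 | ethyl (2E,6R)-6-acetyl-4-(tert-butyldimethylsilyloxy)-9-methyl-3-(morpholin-4-yl)-6-(triethylsilyloxy)deca-2,8-dienoate, both C4 epimers | CCOC(=O)/C=C(/N1CCOCC1)C(O[Si](C)(C)C(C)(C)C)C[C@](O[Si](CC)(CC)CC)(CC=C(C)C)C(C)=O | intermediate (not isolated)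
17 | ethyl (6R)-6-acetyl-4-(tert-butyldimethylsilyloxy)-9-methyl-3-oxo-6-(triethylsilyloxy)dec-8-enoate, both C4 epimers | CCOC(=O)CC(=O)C(O[Si](C)(C)C(C)(C)C)C[C@](O[Si](CC)(CC)CC)(CC=C(C)C)C(C)=O | intermediate
18 | 2-hydroxy-4-methoxybenzaldehyde | COc1ccc(C=O)c(O)c1 | starting material
19 | 3-[(4R)-4-acetyl-2-(tert-butyldimethylsilyloxy)-7-methyl-4-(triethylsilyloxy)oct-6-enoyl]-7-methoxy-2H-chromen-2-one, both C6' epimers | COc1ccc2cc(C(=O)C(O[Si](C)(C)C(C)(C)C)C[C@](O[Si](CC)(CC)CC)(CC=C(C)C)C(C)=O)c(=O)oc2c1 | intermediate (precursor of the key step)
20 | 3-[(4R)-6-(tert-butyldimethylsilyloxy)-1-hydroxy-4-(3-methylbut-2-en-1-yl)-3-oxo-4-(triethylsilyloxy)cyclohexyl]-7-methoxy-2H-chromen-2-one, mixture at C1' and C6' | COc1ccc2cc(C3(O)CC(=O)[C@@](O[Si](CC)(CC)CC)(CC=C(C)C)CC3O[Si](C)(C)C(C)(C)C)c(=O)oc2c1 | intermediate (not isolated)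
21 | 3-[(4R)-6-(tert-butyldimethylsilyloxy)-4-(3-methylbut-2-en-1-yl)-3-oxo-4-(triethylsilyloxy)cyclohex-1-en-1-yl]-7-methoxy-2H-chromen-2-one, both C6' epimers | COc1ccc2cc(C3=CC(=O)[C@@](O[Si](CC)(CC)CC)(CC=C(C)C)CC3O[Si](C)(C)C(C)(C)C)c(=O)oc2c1 | intermediate (product of the key step)
22 | 3-[(4R)-4,6-dihydroxy-4-(3-methylbut-2-en-1-yl)-3-oxocyclohex-1-en-1-yl]-7-methoxy-2H-chromen-2-one, both C6' epimers | COc1ccc2cc(C3=CC(=O)[C@@](O)(CC=C(C)C)CC3O)c(=O)oc2c1 | intermediate
23 | 3-[(4R)-4-hydroxy-4-(3-methylbut-2-en-1-yl)-3,6-dioxocyclohex-1-en-1-yl]-7-methoxy-2H-chromen-2-one | COc1ccc2cc(C3=CC(=O)[C@@](O)(CC=C(C)C)CC3=O)c(=O)oc2c1 | target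

Total step count: 13. Longest linear sequence: 13 steps (1 to 23); 3, 12 and 18 are purchased and enter directly.

Least certain steps

Step 11 (key step). The most likely failures are consumption of the 3-acylcoumarin by the secondary amine (conjugate addition at coumarin C4 followed by lactone aminolysis) and stalling at the aldol stage, because C1' is flanked by the coumarin and by the C6' silyloxy carbon. The fallback is amine-free and sets out from 19. Soft enolisation (Me3SiOTf, Et3N, CH2Cl2, −20 °C) should give the trimethylsilyl enol ether of the methyl ketone F1, the methyl group being the only accessible enolisable position. TiCl4 at −78 °C, which can chelate the C1' ketone together with the coumarin C2 carbonyl, should then effect an intramolecular Mukaiyama aldol addition to the tertiary aldol 20, here isolated. Acylation of its hydroxyl group ((CF3CO)2O, pyridine) to the trifluoroacetate F2 and E1cB elimination with DBU would bring the route back at 21.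

Step 3. The most likely failure is hydride attack on the acylal carbonyl of the dioxolanone in competition with the mixed anhydride, or incomplete activation of the hindered acid, either of which lowers throughput. The fallback changes the order of events so that the reduction precedes the alkene, and sets out from 2. BH3·SMe2 (THF, 0 °C), now harmless, should reduce the acid to (2R,5R)-2-tert-butyl-5-(2-hydroxyethyl)-1,3-dioxolan-4-one F3. Silylation (t-BuMe2SiCl, imidazole) gives the silyl ether F4. Deprotonation with LiN(iPr)2 (THF, −78 °C) and alkylation with 3, again trans to the tert-butyl group, gives the prenylated silyl ether F5. Aqueous HF in MeCN removes the silyl group, and the liberated alcohol 7 lactonises with loss of pivalaldehyde, returning to the route at 8.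

Step 5. The most likely failures are a second addition of methyllithium, if the hemiketalate opens before the quench, and base-induced migration of the triethylsilyl group from the tertiary to the primary oxygen. The fallback avoids carbanions and alkoxides and sets out from 9. Petasis methylenation (Cp2TiMe2, toluene, 70 °C) should convert the lactone carbonyl into the exocyclic enol ether (3R)-2-methylidene-3-(3-methylbut-2-en-1-yl)-3-(triethylsilyloxy)oxolane F6; the trisubstituted prenyl alkene should not react. Mild hydration (aq. oxalic acid, THF) gives the hemiketal and thus 10, where the route is rejoined.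

Step 9. The most likely failures are loss of the tertiary triethylsilyl ether or incomplete hydrolysis of the vinylogous carbamate in the acidic second stage, and side reactions between the amine and the methyl ketone. The fallback introduces the oxygen through boron and sets out from 15. Copper-catalysed conjugate borylation (CuCl, NaOt-Bu, Xantphos, B2pin2, MeOH, THF) should give the (Z)-β-boryl enoate F7 by syn addition with boron on the carbon remote from the ester. Oxidation with NaBO3·4H2O (THF/H2O) converts the C–B bond into the enol and hence into 17, without acid and without amine.

## Further compounds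

F1 | step 11 | 3-[(4R)-2-(tert-butyldimethylsilyloxy)-7-methyl-4-(triethylsilyloxy)-4-[1-(trimethylsilyloxy)ethenyl]oct-6-enoyl]-7-methoxy-2H-chromen-2-one, both C6' epimers | COc1ccc2cc(C(=O)C(O[Si](C)(C)C(C)(C)C)C[C@](O[Si](CC)(CC)CC)(CC=C(C)C)C(=C)O[Si](C)(C)C)c(=O)oc2c1
F2 | step 11 | trifluoroacetate of 20 at the C1' hydroxyl, mixture at C1' and C6' | COc1ccc2cc(C3(OC(=O)C(F)(F)F)CC(=O)[C@@](O[Si](CC)(CC)CC)(CC=C(C)C)CC3O[Si](C)(C)C(C)(C)C)c(=O)oc2c1
F3 | step 3 | (2R,5R)-2-tert-butyl-5-(2-hydroxyethyl)-1,3-dioxolan-4-one | OCC[C@H]1O[C@@H](C(C)(C)C)OC1=O
F4 | step 3 | (2R,5R)-2-tert-butyl-5-[2-(tert-butyldimethylsilyloxy)ethyl]-1,3-dioxolan-4-one | CC(C)(C)[Si](C)(C)OCC[C@H]1O[C@@H](C(C)(C)C)OC1=O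
F5 | step 3 | (2R,5R)-2-tert-butyl-5-[2-(tert-butyldimethylsilyloxy)ethyl]-5-(3-methylbut-2-en-1-yl)-1,3-dioxolan-4-one | CC(C)(C)[Si](C)(C)OCC[C@@]1(CC=C(C)C)O[C@@H](C(C)(C)C)OC1=O
F6 | step 5 | (3R)-2-methylidene-3-(3-methylbut-2-en-1-yl)-3-(triethylsilyloxy)oxolane | C=C1OCC[C@]1(O[Si](CC)(CC)CC)CC=C(C)C
F7 | step 9 | ethyl (2Z,6R)-6-acetyl-4-(tert-butyldimethylsilyloxy)-9-methyl-3-(4,4,5,5-tetramethyl-1,3,2-dioxaborolan-2-yl)-6-(triethylsilyloxy)deca-2,8-dienoate, both C4 epimers | CCOC(=O)/C=C(/B1OC(C)(C)C(C)(C)O1)C(O[Si](C)(C)C(C)(C)C)C[C@](O[Si](CC)(CC)CC)(CC=C(C)C)C(C)=O
A1 | alternative 1 | 2-[2-(tert-butyldimethylsilyloxy)ethyl]prop-2-en-1-ol | C=C(CO)CCO[Si](C)(C)C(C)(C)C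
A2 | alternative 1 | (R)-{2-[2-(tert-butyldimethylsilyloxy)ethyl]oxiran-2-yl}methanol | OC[C@]1(CCO[Si](C)(C)C(C)(C)C)CO1
A3 | alternative 2 | (3R)-3-(3-methylbut-2-en-1-yl)-5-(phenylsulfonyl)-3-(triethylsilyloxy)dihydrofuran-2(3H)-one, both C5 epimers | O=C1OC(S(=O)(=O)c2ccccc2)C[C@]1(O[Si](CC)(CC)CC)CC=C(C)C
A4 | alternative 2 | 7-methoxy-3-[(E)-2-nitroethenyl]-2H-chromen-2-one | COc1ccc2cc(/C=C/[N+](=O)[O-])c(=O)oc2c1
A5 | alternative 2 | 3-[(4R)-4-(3-methylbut-2-en-1-yl)-3,6-dioxo-4-(triethylsilyloxy)cyclohex-1-en-1-yl]-7-methoxy-2H-chromen-2-one | COc1ccc2cc(C3=CC(=O)[C@@](O[Si](CC)(CC)CC)(CC=C(C)C)CC3=O)c(=O)oc2c1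
A6 | alternative 3 | (1E)-3-(7-methoxy-2-oxo-2H-chromen-3-yl)buta-1,3-dien-1-yl acetate | COc1ccc2cc(C(=C)/C=C/OC(C)=O)c(=O)oc2c1
A7 | alternative 3 | 1-formylethenyl benzoate, α-(benzoyloxy)acrolein | C=C(OC(=O)c1ccccc1)C=O
A8 | alternative 3 | cyclohexene adduct with quaternary benzoyloxy aldehyde and allylic acetate at C3' | COc1ccc2cc(C3=C[C@@H](OC(C)=O)[C@@](OC(=O)c4ccccc4)(C=O)CC3)c(=O)oc2c1
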